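There are 3 questions, and we take the first one first, with a single number read from the earlier runs.

| setting | autumn | midnight | dusk | flask |
|---|---|---|---|---|
| Z | 0.090 M | 0.14 M | 0.18 M | 0.18 M |
| Q | 34 mM (held) | 34 mM (held) | 34 mM (held) | 34 mM (held) |
| L | 3.2 mM | 3.2 mM | 4.8 mM | 3.2 mM |
| remark | run made earlier | run made earlier | run made earlier |  |
| time |  |  |  | 2.5 h |

- autumn (time / h: G / %): 0.667: 15.6; 1.33: 31.9; 2.00: 44.3; 2.50: 53.6
- midnight (time / h: G / %): 0.333: 8.2; 0.833: 19.8; 1.50: 35.0; 2.50: 53.6
- dusk (time / h: G / %): 0.200: 4.3; 0.500: 14.2; 1.00: 29.0; 2.50: 59.6

(each reading ± 0.5 percentage points)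

- at the start none of Q is in solution

1. amount of G at 2.5 h, in percent of the Z charged
2. the change that raises the amount of G at 2.5 h, in percent of the Z charged most ("none" if none brings more than 2 percentage points) (beta / alpha / zeta / none)
3. amount of G at 2.5 h, in percent of the Z charged, after alpha

- beta: doubling the saturation concentration of Q, all else as stated
- alpha: doubling the transfer coefficient of Q, all else as stated
- zeta: doubling the amount of L, all else as stated

1. The midnight run reached 53.6% of G at 2.5 h, which gives 0.768 for the exponent, the natural logarithm of the Z charged over the Z left. We compare exponents at this reading time and no other.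

2. The bench rule for a pseudo-first-order reaction says that, at one L, one Q and one reading time, the exponent ignores the charge of Z. The autumn run and the midnight run support it, since they read 53.6% and 53.6% on charges a factor 1.56 apart.

3. The flask has the L of those runs, and its Z is a factor 1.29 above the midnight charge. So we keep the exponent and commit to 53.6% of G.

4. A second bench rule makes the exponent proportional to L, at one Q and one reading time, and the dusk run marks its border. Its L is a factor 1.50 above the midnight run's and its Z is 0.18 M, a change the first bench rule sets aside, but its 59.6% gives an exponent of 0.906, a factor of only 1.18, less than the rule asks.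

5. So we read the exponent as growing with L to the power 0.409, a reading that carries the scatter of the runs. For doubling L in the flask we then reckon 63.9% of G. The autumn, midnight and dusk runs share 34 mM of Q, so their exponents give us no figure for alpha or beta.

6. The forecast gives 53.6%, names beta as the best change and puts alpha at 56%, adding of the order in Q, “This order is untested”.

    Q ⇌ X, rate k1*(csat - [X]) (kL = 0.460 min⁻¹)
    Z + X + L → L + G (k = 370 M⁻² min⁻¹)
    X → E (k = 0.0390 min⁻¹)
    X ⇌ J (K = 7.10, k = 0.180 min⁻¹)
    2 L ⇌ D, settled at all times (K = 5400 M⁻¹)

The flask gives 52.7%, an exponent of 0.749 against our 0.768. Its best change is beta, worth 25 percentage points, and alpha gives 56.7%. The neighbouring flask is this one with 0.0054 M of L. There the power 0.409 raises our exponent to 0.951 and G to 61.4%. That neighbour gives 62.6%, an exponent of 0.983, more than we reckoned. At its end L stands at 12.3% of its charge and D at 87.7%, where the flask has 15.6% and 84.4%.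

(The runs come from a simulation for an exercise; the scatter is artificial.)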